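## Retrosynthetic overview
1. Feature: the ketone carbon C5 of the ten-membered ring and the exocyclic methylene C11=C13 on the γ-lactone ring form a γ,δ-unsaturated ketone, O=C5–C6H2–C7H–C11(=C13H2). This is a Carroll/Claisen retron, and its σ-bond C6–C7 is a bond of the ten-membered ring.
2. Key disconnection C6–C7: CO2 is put back between C6 and an oxygen on C13. This gives a temporary 14-membered β-keto lactone of a 3-(hydroxymethyl)butenolide, and from it an open-chain tert-butyl β-keto ester with a free C13–OH.
3. Appendage disconnections: C5–C6 (Roskamp homologation of an aldehyde unmasked from a vinyl group), C11–C13 (Stille hydroxymethylation of an α-bromobutenolide) and the C9 ester (Steglich).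
4. C8–C9: vinylogous Mukaiyama aldol of a 3-bromo-2-silyloxyfuran with an α-silyloxy aldehyde, with C8 and C9 relayed from C10. The aldehyde comes from (R)-β-citronellene (C4 bought) by allylic oxidation, Sharpless epoxidation (C10) and hydride opening.
5. Ring order: the five-membered lactone ring enters intact as the furanone ring. The 14-membered lactone is formed and consumed in the key flask. The ten-membered carbocycle is closed last.

Key step: step 12

Remark: locants follow germacrane numbering (ring C1–C10 with ketone C5 and carbinol C10; lactone C7, C8, C11, C12; methylene C13; methyls C14 on C10 and C15 on C4); the acyl group is taken as (R)-2-methylbutanoyl, as drawn in the given SMILES, and the compounds marked as starting materials in the list are taken as commercial.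

## Route

Step 1
Reactants: 1 (R)-β-citronellene, (3R)-3,7-dimethylocta-1,6-diene
Product: 2 (2E,6R)-2,6-dimethylocta-2,7-dien-1-ol
Conditions: SeO2 (cat.), t-BuOOH, salicylic acid (cat.), CH2Cl2, 0 °C → rt
Reagents that add atoms: tert-butyl hydroperoxide, CC(C)(C)OO
Why: Riley allylic oxidation (ene reaction, then [2,3] shift) attacks only the electron-rich trisubstituted alkene and oxidises the methyl group trans to the chain, so the E allylic alcohol should form while the bought C4 centre and the vinyl group stay untouched.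

Step 2
Reactants: 2 (2E,6R)-2,6-dimethylocta-2,7-dien-1-ol
Product: 3 {(2R,3R)-2-methyl-3-[(3R)-3-methylpent-4-en-1-yl]oxiran-2-yl}methanol
Conditions: Ti(Oi-Pr)4 (cat.), D-(−)-diethyl tartrate (cat.), t-BuOOH, 4 Å MS, CH2Cl2, −20 °C
Reagents that add atoms: tert-butyl hydroperoxide, CC(C)(C)OO
Why: Sharpless asymmetric epoxidation, in which the D-(−)-tartrate catalyst delivers oxygen to the face that gives the (2R,3R)-epoxide and so fixes the C10–O bond under catalyst control, while the isolated vinyl group is inert.

Step 3
Reactants: 3 {(2R,3R)-2-methyl-3-[(3R)-3-methylpent-4-en-1-yl]oxiran-2-yl}methanol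
Product: 4 (2S,6R)-2,6-dimethyloct-7-ene-1,2-diol
Conditions: LiAlH4, THF, 0 °C → rt; aq. NaOH work-up
Reagents that add atoms: none
Why: SN2 hydride opening of a 2-methyl-2,3-epoxy alcohol takes place at the less hindered secondary carbon (C1), so the C10–O bond and the C10 configuration are retained and the tertiary/primary 1,2-diol results.

Step 4
Reactants: 4 (2S,6R)-2,6-dimethyloct-7-ene-1,2-diol
Product: 5 (2S,6R)-2,6-dimethyl-1,2-bis(triethylsilyloxy)oct-7-ene
Conditions: TESOTf, 2,6-lutidine, CH2Cl2, 0 °C
Reagents that add atoms: triethylsilyl triflate, CC[Si](CC)(CC)OS(=O)(=O)C(F)(F)F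
Why: Silylation with a silyl triflate is strong enough for the tertiary carbinol as well as the primary one, and no stereocentre is touched.

Step 5
Reactants: 5 (2S,6R)-2,6-dimethyl-1,2-bis(triethylsilyloxy)oct-7-ene
Product: 6 (2S,6R)-2,6-dimethyl-2-(triethylsilyloxy)oct-7-enal
Conditions: (COCl)2, DMSO, CH2Cl2, −78 → −40 °C; Et3N, −78 °C → rt
Reagents that add atoms: none
Why: Swern oxidation applied directly to a primary triethylsilyl ether cleaves only the unhindered primary O–Si bond and oxidises that carbon to the aldehyde, while the tertiary TES ether survives and the quaternary α-carbon cannot epimerise.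

Step 6
Reactants: 7 3-bromofuran-2(5H)-one
Product: 8 3-bromo-2-(triisopropylsilyloxy)furan
Conditions: TIPSOTf, Et3N, CH2Cl2, 0 °C
Reagents that add atoms: triisopropylsilyl triflate, CC(C)[Si](OS(=O)(=O)C(F)(F)F)(C(C)C)C(C)C
Why: Soft enolisation and O-silylation of a butenolide gives the aromatic 2-silyloxyfuran, which is the standard preparation of a dienol silyl ether.

Step 7
Reactants: 6 (2S,6R)-2,6-dimethyl-2-(triethylsilyloxy)oct-7-enal; 8 3-bromo-2-(triisopropylsilyloxy)furan
Product: 9 (5S)-3-bromo-5-[(1R,2S,6R)-1-hydroxy-2,6-dimethyl-2-(triethylsilyloxy)oct-7-en-1-yl]furan-2(5H)-one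
Conditions: BF3·OEt2, CH2Cl2, −78 °C; aq. NaHCO3
Reagents that add atoms: none
Why: Vinylogous Mukaiyama aldol reaction in which the silyloxyfuran attacks through its γ-carbon in the open Lewis-acid transition state that favours the 8,9-threo pair, and the non-chelated α-silyloxy aldehyde is attacked anti to the C10–O bond (polar Felkin–Anh), which should give the 9,10-erythro relationship, so C8 and C9 are both relayed from C10.

Step 8
Reactants: 9 (5S)-3-bromo-5-[(1R,2S,6R)-1-hydroxy-2,6-dimethyl-2-(triethylsilyloxy)oct-7-en-1-yl]furan-2(5H)-one; 10 (R)-2-methylbutanoic acid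
Product: 11 (1R,2S,6R)-1-[(2S)-4-bromo-5-oxo-2,5-dihydrofuran-2-yl]-2,6-dimethyl-2-(triethylsilyloxy)oct-7-en-1-yl (2R)-2-methylbutanoate
Conditions: DCC, DMAP (cat.), excess 10, CH2Cl2, 0 °C → rt
Reagents that add atoms: none
Why: Steglich esterification acylates the only free hydroxyl with retention at C9, the acyl stereocentre is bought, and the excess acid buffers the medium so that the acidic C8–H of the butenolide should not epimerise.

Step 9
Reactants: 11 (1R,2S,6R)-1-[(2S)-4-bromo-5-oxo-2,5-dihydrofuran-2-yl]-2,6-dimethyl-2-(triethylsilyloxy)oct-7-en-1-yl (2R)-2-methylbutanoate; 12 (tributylstannyl)methanol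
Product: 13 (1R,2S,6R)-1-[(2S)-4-(hydroxymethyl)-5-oxo-2,5-dihydrofuran-2-yl]-2,6-dimethyl-2-(triethylsilyloxy)oct-7-en-1-yl (2R)-2-methylbutanoate
Conditions: Pd2(dba)3 (cat.), AsPh3 (cat.), CuI (cat.), NMP, 45 °C
Reagents that add atoms: none
Why: Stille cross-coupling of the activated α-bromobutenolide with the hydroxymethyl stannane under neutral, copper-accelerated conditions introduces C13 with its free hydroxyl and involves no stereocentre.

Step 10
Reactants: 13 (1R,2S,6R)-1-[(2S)-4-(hydroxymethyl)-5-oxo-2,5-dihydrofuran-2-yl]-2,6-dimethyl-2-(triethylsilyloxy)oct-7-en-1-yl (2R)-2-methylbutanoate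
Product: 15 (1R,2S,6R)-1-[(2S)-4-(hydroxymethyl)-5-oxo-2,5-dihydrofuran-2-yl]-2,6-dimethyl-7-oxo-2-(triethylsilyloxy)heptyl (2R)-2-methylbutanoate, via secondary ozonide of the vinyl group 14 (not isolated)
Conditions: O3, CH2Cl2, −78 °C (Sudan III end point); Me2S, −78 °C → rt
Reagents that add atoms: ozone, [O-][O+]=O
Why: Ozonolysis with reductive work-up cleaves the monosubstituted vinyl group far faster than the trisubstituted, carbonyl-conjugated butenolide alkene, and the neutral work-up should keep the α-centre C4 intact.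

Step 11
Reactants: 15 (1R,2S,6R)-1-[(2S)-4-(hydroxymethyl)-5-oxo-2,5-dihydrofuran-2-yl]-2,6-dimethyl-7-oxo-2-(triethylsilyloxy)heptyl (2R)-2-methylbutanoate; 16 tert-butyl diazoacetate
Product: 17 tert-butyl (4R,8S,9R)-9-[(2S)-4-(hydroxymethyl)-5-oxo-2,5-dihydrofuran-2-yl]-4,8-dimethyl-9-{[(2R)-2-methylbutanoyl]oxy}-3-oxo-8-(triethylsilyloxy)nonanoate
Conditions: SnCl2 (cat.), CH2Cl2, rt
Reagents that add atoms: none
Why: Roskamp reaction (Lewis-acid-catalysed addition of the diazoacetate to the aldehyde, 1,2-hydride shift and loss of N2) gives the β-keto ester under nearly neutral conditions that preserve C4 and C8.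

Step 12
Reactants: 17 tert-butyl (4R,8S,9R)-9-[(2S)-4-(hydroxymethyl)-5-oxo-2,5-dihydrofuran-2-yl]-4,8-dimethyl-9-{[(2R)-2-methylbutanoyl]oxy}-3-oxo-8-(triethylsilyloxy)nonanoate
Product: 21 10-O-triethylsilyl-ineupatorolide A, via acylketene 18 (not isolated), via 14-membered β-keto lactone 19 (not isolated), via ten-membered β-keto acid 20 (not isolated)
Conditions: dry, degassed mesitylene (0.5 mM), BHT (cat.), 165 °C, slow syringe-pump addition, then continued heating
Reagents that add atoms: none
Why: Proposed new method: thermal loss of tert-butanol from the tert-butyl β-keto ester gives acylketene 18, which at high dilution is captured by the only free hydroxyl (primary, allylic C13–OH) and so closes the temporary 14-membered β-keto lactone 19 by O-acylation, the closest known type being acylketene macrolactonisation. In 19 the ketene-hemiacetal tautomer holds the array C6=C(OH)–O–C13–C11=C7, and a Carroll-type [3,3] shift (closest known types: the Carroll rearrangement of allyl β-keto esters and the four-atom Claisen ring contraction of macrolides) forms C6–C7, breaks C13–O and moves the alkene to C11=C13, so the ten-membered carbocycle is closed by suprafacial sigmatropic ring contraction (14 → 10) through a chair array in which C5 and C8 sit gauche about the new bond. The shift is polarity-matched, because the electron-rich enol carbon C6 bonds to the β-carbon C7 of the unsaturated lactone, so the same reorganisation could also run stepwise as a 6-endo Michael addition followed by E1cB loss of the C13 carboxylate, and loss of CO2 from β-keto acid 20 makes it irreversible and pays for the medium-ring strain. C7 is the only lasting new stereocentre and is controlled by C8: bonding on the butenolide face anti to the C8–C9 bond gives a C6–C7–C8–C9 torsion near 150°, as a cyclodecane ring prefers, whereas syn attack needs a nearly eclipsed torsion, so the trans-fused lactone should result, and the transient centre at C6 is erased by decarboxylation. Regioselectivity (C7 and not C13) is secured by the tether, since bonding of C6 to C13 would need a four-membered ring, and chemoselectivity is secured by the TES ether on the tertiary C10 oxygen and by the absence of base, which protects C8–H and C4–H.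

Step 13
Reactants: 21 10-O-triethylsilyl-ineupatorolide A
Product: 22 ineupatorolide A
Conditions: HF·pyridine, THF, 0 °C → rt
Reagents that add atoms: none
Why: Fluoride-mediated cleavage of the tertiary silyl ether under weakly acidic conditions leaves the α-methylene lactone, the C9 ester and the epimerisable C4 untouched.

## Compound list
1 | (R)-β-citronellene, (3R)-3,7-dimethylocta-1,6-diene | CC(C)=CCC[C@@H](C)C=C | starting material
2 | (2E,6R)-2,6-dimethylocta-2,7-dien-1-ol | OC/C(C)=C/CC[C@@H](C)C=C | intermediate
3 | {(2R,3R)-2-methyl-3-[(3R)-3-methylpent-4-en-1-yl]oxiran-2-yl}methanol | OC[C@@]1(C)O[C@@H]1CC[C@@H](C)C=C | intermediate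
4 | (2S,6R)-2,6-dimethyloct-7-ene-1,2-diol | OC[C@@](C)(O)CCC[C@@H](C)C=C | intermediate
5 | (2S,6R)-2,6-dimethyl-1,2-bis(triethylsilyloxy)oct-7-ene | CC[Si](CC)(CC)OC[C@@](C)(O[Si](CC)(CC)CC)CCC[C@@H](C)C=C | intermediate
6 | (2S,6R)-2,6-dimethyl-2-(triethylsilyloxy)oct-7-enal | O=C[C@@](C)(O[Si](CC)(CC)CC)CCC[C@@H](C)C=C | intermediate
7 | 3-bromofuran-2(5H)-one | O=C1OCC=C1Br | starting material
8 | 3-bromo-2-(triisopropylsilyloxy)furan | CC(C)[Si](Oc1occc1Br)(C(C)C)C(C)C | intermediate
9 | (5S)-3-bromo-5-[(1R,2S,6R)-1-hydroxy-2,6-dimethyl-2-(triethylsilyloxy)oct-7-en-1-yl]furan-2(5H)-one | BrC1=C[C@H](OC1=O)[C@@H](O)[C@@](C)(O[Si](CC)(CC)CC)CCC[C@@H](C)C=C | intermediate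
10 | (R)-2-methylbutanoic acid | OC(=O)[C@H](C)CC | starting material
11 | C9 (2R)-2-methylbutanoate of 9 (4R,8S,9R,10S) | BrC1=C[C@H](OC1=O)[C@@H](OC(=O)[C@H](C)CC)[C@@](C)(O[Si](CC)(CC)CC)CCC[C@@H](C)C=C | intermediate
12 | (tributylstannyl)methanol | OC[Sn](CCCC)(CCCC)CCCC | starting material
13 | 3-(hydroxymethyl)butenolide ester with intact vinyl group (4R,8S,9R,10S) | OCC1=C[C@H](OC1=O)[C@@H](OC(=O)[C@H](C)CC)[C@@](C)(O[Si](CC)(CC)CC)CCC[C@@H](C)C=C | intermediate
14 | secondary ozonide (1,2,4-trioxolane) of 13, epimers at the new acetal carbon | OCC1=C[C@H](OC1=O)[C@@H](OC(=O)[C@H](C)CC)[C@@](C)(O[Si](CC)(CC)CC)CCC[C@@H](C)C2OCOO2 | intermediate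
15 | C5 aldehyde (4R,8S,9R,10S) | OCC1=C[C@H](OC1=O)[C@@H](OC(=O)[C@H](C)CC)[C@@](C)(O[Si](CC)(CC)CC)CCC[C@@H](C)C=O | intermediate
16 | tert-butyl diazoacetate | CC(C)(C)OC(=O)C=[N+]=[N-] | starting material
17 | open-chain tert-butyl β-keto ester with free C13–OH (4R,8S,9R,10S) | OCC1=C[C@H](OC1=O)[C@@H](OC(=O)[C@H](C)CC)[C@@](C)(O[Si](CC)(CC)CC)CCC[C@@H](C)C(=O)CC(=O)OC(C)(C)C | intermediate
18 | acylketene | OCC1=C[C@H](OC1=O)[C@@H](OC(=O)[C@H](C)CC)[C@@](C)(O[Si](CC)(CC)CC)CCC[C@@H](C)C(=O)C=C=O | intermediate
19 | 14-membered β-keto lactone spanning C13–O and C6, fused to the butenolide | O1CC2=C[C@H](OC2=O)[C@@H](OC(=O)[C@H](C)CC)[C@@](C)(O[Si](CC)(CC)CC)CCC[C@@H](C)C(=O)CC1=O | intermediate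
20 | ten-membered β-keto acid (CO2H on C6; C6 configuration inconsequential and left open) | C=C1C(=O)O[C@@H]2[C@@H](OC(=O)[C@H](C)CC)[C@@](C)(O[Si](CC)(CC)CC)CCC[C@@H](C)C(=O)C(C(=O)O)[C@@H]12 | intermediate
21 | 10-O-triethylsilyl-ineupatorolide A | C=C1C(=O)O[C@@H]2[C@@H](OC(=O)[C@H](C)CC)[C@@](C)(O[Si](CC)(CC)CC)CCC[C@@H](C)C(=O)C[C@@H]12 | intermediate
22 | ineupatorolide A (4R,7S,8S,9R,10S,2'R) | C=C1C(=O)O[C@@H]2[C@@H](OC(=O)[C@H](C)CC)[C@@](C)(O)CCC[C@@H](C)C(=O)C[C@@H]12 | target

## Summary
Total step count: 13. Longest linear sequence: 12 steps (1 → 22 through steps 1–5 and 7–13).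

## Steps most likely to fail

**Step 12 (new method).**
- What may go wrong:
  - The acylketene may be consumed by oligomerisation or by traces of water before the large ring closes.
  - The 14-membered lactone may form, but its sigmatropic contraction may be too slow at temperatures the α-methylene lactone tolerates.
  - Bond formation may take place on the butenolide face syn to C9.
- Fallback (known chemistry, sets out from 17, comes back at 22): an intramolecular SN2′ alkylation replaces the pericyclic contraction.
  - Appel bromination (CBr4, PPh3) of the C13 alcohol gives the allylic bromide F1.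
  - DABCO converts it into the quaternary ammonium salt F2. The bulky leaving group blocks direct displacement at C13.
  - Cs2CO3 in MeCN under high dilution lets the β-keto ester carbanion attack C7 anti to C9 and expel DABCO. This gives the ten-membered tert-butyl β-keto ester F3, which already carries the exocyclic methylene.
  - TFA in CH2Cl2 removes the tert-butyl and TES groups to give the β-keto acid F4, and gentle warming decarboxylates it to 22.

**Step 7.**
- What may go wrong: discrimination between the methyl group and the chain on the quaternary C10 may be weak. Facial selectivity at the aldehyde would then be poor, and the 8,9-threo preference could also erode with the bulky partners.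
- Fallback (sets out from 6, comes back at 13): reagent control replaces 1,2-induction, and the butenolide is built by metathesis.
  - Brown-type alkoxyallylboration of 6 uses (Z)-γ-(methoxymethoxy)allyldiisopinocampheylborane, taking the Ipc antipode that attacks the face leading to 9R. It gives the syn mono-MOM diol F5.
  - ZnBr2/n-PrSH removes the MOM group to give the diol F6.
  - 2-[(4-Methoxybenzyloxy)methyl]acrylic acid F7 is made from commercial 2-(bromomethyl)acrylic acid and sodium 4-methoxybenzyl oxide. It is attached with DIC and catalytic DMAP to the less hindered allylic C8–OH to give the acrylate F8.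
  - Ring-closing metathesis (Grubbs second-generation catalyst, dilute toluene, 80 °C) closes the five-membered ring much faster than anything happens at the remote vinyl group. It gives the PMB-protected butenolide carbinol F9.
  - Steglich esterification with 10 gives the ester F10, and DDQ in buffered CH2Cl2 releases 13.

**Step 9.**
- What may go wrong: transmetalation of the hydroxymethyl stannane may be slow, and protodebromination or palladium-induced degradation of the base- and heat-sensitive butenolide may compete.
- Fallback (sets out from 8, comes back at 13): C13 is installed on the furan before the fragments are joined.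
  - Bromine–lithium exchange of 8 (n-BuLi, −78 °C), trapping with formaldehyde and silylation of the alkoxide with TESCl give 3-[(triethylsilyloxy)methyl]-2-(triisopropylsilyloxy)furan F11.
  - Its vinylogous Mukaiyama aldol reaction with 6 (BF3·OEt2, −78 °C) gives the carbinol F12.
  - Steglich esterification with 10 gives the ester F13.
  - PPTS in MeOH at 0 °C cleaves the primary TES ether selectively in the presence of the tertiary one and gives 13.

## Further compounds
F1 | step 12 | C13 allylic bromide of 17 | BrCC1=C[C@H](OC1=O)[C@@H](OC(=O)[C@H](C)CC)[C@@](C)(O[Si](CC)(CC)CC)CCC[C@@H](C)C(=O)CC(=O)OC(C)(C)C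
F2 | step 12 | C13 DABCO ammonium bromide | [Br-].C([N+]12CCN(CC1)CC2)C3=C[C@H](OC3=O)[C@@H](OC(=O)[C@H](C)CC)[C@@](C)(O[Si](CC)(CC)CC)CCC[C@@H](C)C(=O)CC(=O)OC(C)(C)C
F3 | step 12 | ten-membered tert-butyl β-keto ester (ester on C6, C6 configuration left open) | C=C1C(=O)O[C@@H]2[C@@H](OC(=O)[C@H](C)CC)[C@@](C)(O[Si](CC)(CC)CC)CCC[C@@H](C)C(=O)C(C(=O)OC(C)(C)C)[C@@H]12
F4 | step 12 | desilylated ten-membered β-keto acid (C6 configuration left open) | C=C1C(=O)O[C@@H]2[C@@H](OC(=O)[C@H](C)CC)[C@@](C)(O)CCC[C@@H](C)C(=O)C(C(=O)O)[C@@H]12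
F5 | step 7 | syn alkoxyallylboration adduct (C8–OMOM, C9–OH) | C=C[C@H](OCOC)[C@@H](O)[C@@](C)(O[Si](CC)(CC)CC)CCC[C@@H](C)C=C
F6 | step 7 | C8,C9 syn diol | C=C[C@H](O)[C@@H](O)[C@@](C)(O[Si](CC)(CC)CC)CCC[C@@H](C)C=C
F7 | step 7 | 2-[(4-methoxybenzyloxy)methyl]acrylic acid | C=C(COCc1ccc(OC)cc1)C(=O)O
F8 | step 7 | C8 acrylate of F6 | C=C[C@H](OC(=O)C(=C)COCc1ccc(OC)cc1)[C@@H](O)[C@@](C)(O[Si](CC)(CC)CC)CCC[C@@H](C)C=C
F9 | step 7 | 3-(PMB-oxymethyl)butenolide carbinol | COc1ccc(COCC2=C[C@H](OC2=O)[C@@H](O)[C@@](C)(O[Si](CC)(CC)CC)CCC[C@@H](C)C=C)cc1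
F10 | step 7 | C9 (2R)-2-methylbutanoate of F9 | COc1ccc(COCC2=C[C@H](OC2=O)[C@@H](OC(=O)[C@H](C)CC)[C@@](C)(O[Si](CC)(CC)CC)CCC[C@@H](C)C=C)cc1
F11 | step 9 | 3-[(triethylsilyloxy)methyl]-2-(triisopropylsilyloxy)furan | CC[Si](CC)(CC)OCc1ccoc1O[Si](C(C)C)(C(C)C)C(C)C
F12 | step 9 | 3-(TES-oxymethyl)butenolide carbinol | CC[Si](CC)(CC)OCC1=C[C@H](OC1=O)[C@@H](O)[C@@](C)(O[Si](CC)(CC)CC)CCC[C@@H](C)C=C
F13 | step 9 | C9 (2R)-2-methylbutanoate of F12 | CC[Si](CC)(CC)OCC1=C[C@H](OC1=O)[C@@H](OC(=O)[C@H](C)CC)[C@@](C)(O[Si](CC)(CC)CC)CCC[C@@H](C)C=C
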